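**Retrosynthetic overview**
1. Isofeterin 20 (drimane locants: ring A = C1–C5 + C10, ring B = C5–C10, C11 = CH2OAr, C12 = exocyclic CH2) ⇐ decalinol 18 by acetylation at O6 and desilylation at O3.
2. 18 ⇐ one cationic cascade from the monocyclic epoxy allylsilane 17: the cyclopentane C1–C2–C3–C4–C10 is enlarged to ring A (C4 moves from C10 to C5) and ring B is closed (C9–C10) in the same operation.
3. Enabling feature: the cis-5,6-oxirane hangs on C10, a quaternary cyclopentane carbon bonded to the fully substituted C4. Ionization at C5 is answered by the anti C10–C4 bond, which leaves the C6 hydroxyl and a tertiary C10 cation within reach of the (Z)-allylsilane C12–C8=C9.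
4. 17 ⇐ umbelliferone + allylic alcohol 15 ⇐ catalyst-controlled cis-epoxidation of Z-olefin 13 ⇐ enol phosphate/Kumada, Masamune–Brooks and Z-Wittig chain growth on aldehyde 7.
5. 7 ⇐ nitrile methylation and reductive cyanation of silyl ketol 3 ⇐ CBS desymmetrization of 2,2-dimethylcyclopentane-1,3-dione (sets C3). Ring order: five-membered ring bought; ring A (by enlargement) and ring B formed together; coumarin bought.

Key step: step 13

Remarks:
- Drimane locants of the target are used for the same carbons in every precursor.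
- The configuration at C10 of the cyclopentane precursors (set in step 4, drawn as the expected product of methylation anti to the silyloxy group) is of no consequence: C10 becomes a planar cation in step 13, so its epimer would converge on the same product.
- Enolates, ylides, the metalated nitrile and carbocations are described in the Why lines; covalent intermediates of two-stage steps are numbered.
- The catalyst enantiomers in steps 1 and 10 are assigned by the standard models (CBS model; analogy with cis-β-methylstyrene); the antipodal catalyst would be used if the observed sense were opposite.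

**Step 1**
Reactants: 1 2,2-dimethylcyclopentane-1,3-dione
Product: 2 (S)-3-hydroxy-2,2-dimethylcyclopentan-1-one
Conditions: (R)-2-methyl-CBS-oxazaborolidine (15 mol%), BH3·SMe2 (0.7 equiv), THF, −40 °C; MeOH quench
Reagents that add atoms: none
Why: Corey–Bakshi–Shibata reduction desymmetrizes the prochiral dione, the oxazaborolidine–borane complex delivering hydride to one enantiotopic face of a carbonyl with the quaternary carbon as the large group, which sets C3 (S) by catalyst control.

**Step 2**
Reactants: 2 (S)-3-hydroxy-2,2-dimethylcyclopentan-1-one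
Product: 3 (S)-3-[(tert-butyldimethylsilyl)oxy]-2,2-dimethylcyclopentan-1-one
Conditions: TBSOTf, 2,6-lutidine, CH2Cl2, 0 °C
Reagents that add atoms: tert-butyldimethylsilyl triflate, CC(C)(C)[Si](C)(C)OS(=O)(=O)C(F)(F)F
Why: Silyl triflate silylation protects the hindered neopentyl secondary alcohol without touching the non-enolizable side of the ketone.

**Step 3**
Reactants: 3 (S)-3-[(tert-butyldimethylsilyl)oxy]-2,2-dimethylcyclopentan-1-one
Product: 4 (3S)-3-[(tert-butyldimethylsilyl)oxy]-2,2-dimethylcyclopentane-1-carbonitrile (both C1 epimers)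
Conditions: TosMIC, t-BuOK, DME–EtOH, 0 → 40 °C
Reagents that add atoms: p-toluenesulfonylmethyl isocyanide, Cc1ccc(cc1)S(=O)(=O)C[N+]#[C-]
Why: Van Leusen reductive cyanation turns the ketone into the homologous nitrile, a reaction that tolerates cyclopentanones flanked by a quaternary carbon; the new centre need not be controlled because step 4 deprotonates it.

**Step 4**
Reactants: 4 (3S)-3-[(tert-butyldimethylsilyl)oxy]-2,2-dimethylcyclopentane-1-carbonitrile
Product: 5 (1R,3S)-3-[(tert-butyldimethylsilyl)oxy]-1,2,2-trimethylcyclopentane-1-carbonitrile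
Conditions: LDA, THF, −78 °C; MeI, −78 → 0 °C
Reagents that add atoms: iodomethane, CI
Why: C-alkylation of the lithiated nitrile builds the quaternary carbon C10 next to the gem-dimethyl carbon, methyl iodide approaching anti to the silyloxy group.

**Step 5**
Reactants: 5 (1R,3S)-3-[(tert-butyldimethylsilyl)oxy]-1,2,2-trimethylcyclopentane-1-carbonitrile
Product: 7 (1R,3S)-3-[(tert-butyldimethylsilyl)oxy]-1,2,2-trimethylcyclopentane-1-carbaldehyde, via N-aluminated aldimine 6 (not isolated)
Conditions: DIBAL-H, toluene, −78 → 0 °C; then 1 M aq. HCl, 0 °C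
Reagents that add atoms: water, O
Why: DIBAL reduction of the tertiary nitrile stops at the aluminated aldimine, which is hydrolysed on work-up to the non-enolizable aldehyde.

**Step 6**
Reactants: 7 (1R,3S)-3-[(tert-butyldimethylsilyl)oxy]-1,2,2-trimethylcyclopentane-1-carbaldehyde; 8 (2-carboxyethyl)triphenylphosphonium bromide
Product: 9 (Z)-4-{(1S,3S)-3-[(tert-butyldimethylsilyl)oxy]-1,2,2-trimethylcyclopentyl}but-3-enoic acid
Conditions: 8, NaHMDS (2 equiv per 8), THF, −78 → 0 °C; then 7, −78 °C → rt; aq. HCl work-up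
Reagents that add atoms: none
Why: Wittig olefination with the non-stabilized carboxylate ylide gives the Z olefin (C5=C6) under kinetic control, the α-quaternary aldehyde reinforcing cis selectivity.

**Step 7**
Reactants: 9 (Z)-4-{(1S,3S)-3-[(tert-butyldimethylsilyl)oxy]-1,2,2-trimethylcyclopentyl}but-3-enoic acid
Product: 11 methyl (Z)-6-{(1S,3S)-3-[(tert-butyldimethylsilyl)oxy]-1,2,2-trimethylcyclopentyl}-3-oxohex-5-enoate, via acyl imidazolide 10 (not isolated)
Conditions: CDI, THF, rt; then MeO2CCH2CO2K, MgCl2, THF, rt → 45 °C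
Reagents that add atoms: 1,1'-carbonyldiimidazole (imidazolyl group of 10), O=C(n1ccnc1)n1ccnc1; potassium methyl malonate, COC(=O)CC(=O)[O-].[K+]
Why: Masamune–Brooks homologation acylates the magnesium malonate with the acyl imidazolide and decarboxylates to the β-keto ester under near-neutral conditions that do not move the β,γ-olefin.

**Step 8**
Reactants: 11 methyl (Z)-6-{(1S,3S)-3-[(tert-butyldimethylsilyl)oxy]-1,2,2-trimethylcyclopentyl}-3-oxohex-5-enoate
Product: 12 methyl (2Z,5Z)-3-[(diethoxyphosphoryl)oxy]-6-{(1S,3S)-3-[(tert-butyldimethylsilyl)oxy]-1,2,2-trimethylcyclopentyl}hexa-2,5-dienoate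
Conditions: NaH, Et2O, 0 °C; ClP(O)(OEt)2
Reagents that add atoms: diethyl chlorophosphate, CCOP(=O)(Cl)OCC
Why: O-phosphorylation of the chelated sodium enolate of the β-keto ester gives the Z enol phosphate (phosphate cis to the ester).

**Step 9**
Reactants: 12 methyl (2Z,5Z)-3-[(diethoxyphosphoryl)oxy]-6-{(1S,3S)-3-[(tert-butyldimethylsilyl)oxy]-1,2,2-trimethylcyclopentyl}hexa-2,5-dienoate
Product: 13 methyl (2Z,5Z)-6-{(1S,3S)-3-[(tert-butyldimethylsilyl)oxy]-1,2,2-trimethylcyclopentyl}-3-[(trimethylsilyl)methyl]hexa-2,5-dienoate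
Conditions: Me3SiCH2MgCl, Ni(acac)2 (5 mol%), THF, 0 °C → rt
Reagents that add atoms: (trimethylsilyl)methylmagnesium chloride, C[Si](C)(C)C[Mg]Cl
Why: Nickel-catalysed Kumada coupling of the enol phosphate proceeds with retention of olefin geometry, placing C12 cis to C11 and giving an allylsilane whose nucleophilicity is masked by conjugation with the ester.

**Step 10**
Reactants: 13 methyl (2Z,5Z)-6-{(1S,3S)-3-[(tert-butyldimethylsilyl)oxy]-1,2,2-trimethylcyclopentyl}-3-[(trimethylsilyl)methyl]hexa-2,5-dienoate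
Product: 14 methyl (Z)-4-[(2R,3S)-3-{(1R,3S)-3-[(tert-butyldimethylsilyl)oxy]-1,2,2-trimethylcyclopentyl}oxiran-2-yl]-3-[(trimethylsilyl)methyl]but-2-enoate
Conditions: (S,S)-(salen)MnCl [salen = N,N'-bis(3,5-di-tert-butylsalicylidene)cyclohexane-1,2-diaminate] (5 mol%), 4-phenylpyridine N-oxide, aq. NaOCl (pH 11.3), CH2Cl2, 0 °C
Reagents that add atoms: sodium hypochlorite, [Na+].[O-]Cl
Why: Jacobsen–Katsuki epoxidation transfers oxygen syn to the electron-rich cis-disubstituted olefin and leaves the trisubstituted enoate; the salen ligand selects the olefin face (the tert-alkyl group taking the role of the aryl group of cis-β-methylstyrene), which sets C5 (S) and C6 (R) by catalyst control.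

**Step 11**
Reactants: 14 methyl (Z)-4-[(2R,3S)-3-{(1R,3S)-3-[(tert-butyldimethylsilyl)oxy]-1,2,2-trimethylcyclopentyl}oxiran-2-yl]-3-[(trimethylsilyl)methyl]but-2-enoate
Product: 15 (Z)-4-[(2R,3S)-3-{(1R,3S)-3-[(tert-butyldimethylsilyl)oxy]-1,2,2-trimethylcyclopentyl}oxiran-2-yl]-3-[(trimethylsilyl)methyl]but-2-en-1-ol
Conditions: DIBAL-H (2.3 equiv), CH2Cl2, −78 °C; aq. Rochelle salt
Reagents that add atoms: none
Why: DIBAL 1,2-reduction of the enoate at low temperature gives the allylic alcohol and unmasks the allylsilane while the hindered oxirane and the silyl groups stay intact.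

**Step 12**
Reactants: 15 (Z)-4-[(2R,3S)-3-{(1R,3S)-3-[(tert-butyldimethylsilyl)oxy]-1,2,2-trimethylcyclopentyl}oxiran-2-yl]-3-[(trimethylsilyl)methyl]but-2-en-1-ol; 16 7-hydroxycoumarin (umbelliferone)
Product: 17 7-{[(Z)-4-[(2R,3S)-3-{(1R,3S)-3-[(tert-butyldimethylsilyl)oxy]-1,2,2-trimethylcyclopentyl}oxiran-2-yl]-3-[(trimethylsilyl)methyl]but-2-en-1-yl]oxy}-2H-chromen-2-one
Conditions: PPh3, DIAD, THF, 0 °C → rt
Reagents that add atoms: none
Why: Mitsunobu etherification joins the acidic phenol to the primary allylic carbon (SN2 at C11) under neutral conditions that spare the oxirane and the allylsilane.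

**Step 13**
Reactants: 17 7-{[(Z)-4-[(2R,3S)-3-{(1R,3S)-3-[(tert-butyldimethylsilyl)oxy]-1,2,2-trimethylcyclopentyl}oxiran-2-yl]-3-[(trimethylsilyl)methyl]but-2-en-1-yl]oxy}-2H-chromen-2-one
Product: 18 7-{[(3S,5S,6R,9R,10S)-3-[(tert-butyldimethylsilyl)oxy]-6-hydroxydrim-8(12)-en-11-yl]oxy}-2H-chromen-2-one (trans-decalin; axial O3; equatorial O6 and C11)
Conditions: MeAlCl2 (3 equiv), CH2Cl2, −78 °C; aq. NaHCO3/Rochelle salt
Reagents that add atoms: none
Why: Proposed new method: MeAlCl2 activates the cis-oxirane, whose C5–O bond ionizes with anti-periplanar 1,2-shift of C4 from C10 to C5 (Wagner–Meerwein enlargement of the cyclopentane to ring A, inversion at C5, retention at C6), and the resulting tertiary C10 cation is captured by C9 of the (Z)-allylsilane, loss of the silyl group giving the C8=C12 methylene. The closest known reaction types are Lewis-acid rearrangements of epoxides by 1,2-alkyl shift from a neighbouring quaternary carbon (pinene-oxide type, and the D-homoannulation of cyclopentylcarbinyl cations) and epoxide-initiated cation–olefin cyclizations terminated by allylsilanes; their combination on this substrate class is new. Ring A arises by one-carbon ring expansion (1,2-shift), and ring B by 6-endo attack of the C8=C9 π bond on the C10 cation through a chair transition state (SE2' at the allylsilane). C5 is fixed by the oxirane through inversion and C6 is carried over unchanged; C10 (its earlier configuration erased in the planar cation) and C9 are set relative to C5 by the chair, with O6 and the C4–C5 bond equatorial, the Z olefin placing C11 equatorial and the ring fusion trans, as in cyclizations of monocyclofarnesyl cations. The step needs opening at C5 with migration of C4 rather than of C1, the methyl group or hydride: C4 is the only fully substituted migrating carbon, its shift relieves the congested C10–C4 bond between two quaternary carbons and gives a tertiary cation, and the neopentyl C5 cannot be reached directly by the allylsilane (5-endo).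

**Step 14**
Reactants: 18 7-{[(3S,5S,6R,9R,10S)-3-[(tert-butyldimethylsilyl)oxy]-6-hydroxydrim-8(12)-en-11-yl]oxy}-2H-chromen-2-one
Product: 19 7-{[(3S,5S,6R,9R,10S)-6-acetoxy-3-[(tert-butyldimethylsilyl)oxy]drim-8(12)-en-11-yl]oxy}-2H-chromen-2-one
Conditions: Ac2O, pyridine, DMAP (cat.), CH2Cl2, rt
Reagents that add atoms: acetic anhydride, CC(=O)OC(C)=O
Why: DMAP-catalysed acylation esterifies the only free hydroxyl, the equatorial C6 alcohol.

**Step 15**
Reactants: 19 7-{[(3S,5S,6R,9R,10S)-6-acetoxy-3-[(tert-butyldimethylsilyl)oxy]drim-8(12)-en-11-yl]oxy}-2H-chromen-2-one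
Product: 20 Isofeterin
Conditions: HF·pyridine, THF–pyridine, 0 °C → rt
Reagents that add atoms: none
Why: Fluoride-driven desilylation frees the axial C3 alcohol under buffered conditions that spare the acetate, the coumarin lactone and the exocyclic olefin.

**Compound list**
1 | 2,2-dimethylcyclopentane-1,3-dione | CC1(C)C(=O)CCC1=O | starting material
2 | (S)-3-hydroxy-2,2-dimethylcyclopentan-1-one | O[C@H]1CCC(=O)C1(C)C | intermediate
3 | (S)-3-[(tert-butyldimethylsilyl)oxy]-2,2-dimethylcyclopentan-1-one | CC(C)(C)[Si](C)(C)O[C@H]1CCC(=O)C1(C)C | intermediate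
4 | (3S)-3-[(tert-butyldimethylsilyl)oxy]-2,2-dimethylcyclopentane-1-carbonitrile (both C1 epimers) | N#CC1CC[C@H](O[Si](C)(C)C(C)(C)C)C1(C)C | intermediate
5 | (1R,3S)-3-[(tert-butyldimethylsilyl)oxy]-1,2,2-trimethylcyclopentane-1-carbonitrile | N#C[C@]1(C)CC[C@H](O[Si](C)(C)C(C)(C)C)C1(C)C | intermediate
6 | N-(diisobutylalumanyl)aldimine of 7 | CC(C)C[Al](CC(C)C)N=C[C@]1(C)CC[C@H](O[Si](C)(C)C(C)(C)C)C1(C)C | intermediate
7 | (1R,3S)-3-[(tert-butyldimethylsilyl)oxy]-1,2,2-trimethylcyclopentane-1-carbaldehyde | O=C[C@]1(C)CC[C@H](O[Si](C)(C)C(C)(C)C)C1(C)C | intermediate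
8 | (2-carboxyethyl)triphenylphosphonium bromide | OC(=O)CC[P+](c1ccccc1)(c1ccccc1)c1ccccc1.[Br-] | starting material
9 | (Z)-4-{(1S,3S)-3-[(tert-butyldimethylsilyl)oxy]-1,2,2-trimethylcyclopentyl}but-3-enoic acid | OC(=O)C/C=C\[C@]1(C)CC[C@H](O[Si](C)(C)C(C)(C)C)C1(C)C | intermediate
10 | 1-[(Z)-4-{(1S,3S)-3-[(tert-butyldimethylsilyl)oxy]-1,2,2-trimethylcyclopentyl}but-3-enoyl]imidazole | O=C(C/C=C\[C@]1(C)CC[C@H](O[Si](C)(C)C(C)(C)C)C1(C)C)n1ccnc1 | intermediate
11 | methyl (Z)-6-{(1S,3S)-3-[(tert-butyldimethylsilyl)oxy]-1,2,2-trimethylcyclopentyl}-3-oxohex-5-enoate | COC(=O)CC(=O)C/C=C\[C@]1(C)CC[C@H](O[Si](C)(C)C(C)(C)C)C1(C)C | intermediate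
12 | methyl (2Z,5Z)-3-[(diethoxyphosphoryl)oxy]-6-{(1S,3S)-3-[(tert-butyldimethylsilyl)oxy]-1,2,2-trimethylcyclopentyl}hexa-2,5-dienoate | CCOP(=O)(OCC)O/C(C/C=C\[C@]1(C)CC[C@H](O[Si](C)(C)C(C)(C)C)C1(C)C)=C\C(=O)OC | intermediate
13 | methyl (2Z,5Z)-6-{(1S,3S)-3-[(tert-butyldimethylsilyl)oxy]-1,2,2-trimethylcyclopentyl}-3-[(trimethylsilyl)methyl]hexa-2,5-dienoate | COC(=O)/C=C(C[Si](C)(C)C)/C/C=C\[C@]1(C)CC[C@H](O[Si](C)(C)C(C)(C)C)C1(C)C | intermediate
14 | methyl (Z)-4-[(2R,3S)-3-{(1R,3S)-3-[(tert-butyldimethylsilyl)oxy]-1,2,2-trimethylcyclopentyl}oxiran-2-yl]-3-[(trimethylsilyl)methyl]but-2-enoate | COC(=O)/C=C(C[Si](C)(C)C)/C[C@H]1O[C@H]1[C@]1(C)CC[C@H](O[Si](C)(C)C(C)(C)C)C1(C)C | intermediate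
15 | (Z)-4-[(2R,3S)-3-{(1R,3S)-3-[(tert-butyldimethylsilyl)oxy]-1,2,2-trimethylcyclopentyl}oxiran-2-yl]-3-[(trimethylsilyl)methyl]but-2-en-1-ol | OC/C=C(C[Si](C)(C)C)/C[C@H]1O[C@H]1[C@]1(C)CC[C@H](O[Si](C)(C)C(C)(C)C)C1(C)C | intermediate
16 | 7-hydroxycoumarin (umbelliferone) | Oc1ccc2ccc(=O)oc2c1 | starting material
17 | 7-{[(Z)-4-[(2R,3S)-3-{(1R,3S)-3-[(tert-butyldimethylsilyl)oxy]-1,2,2-trimethylcyclopentyl}oxiran-2-yl]-3-[(trimethylsilyl)methyl]but-2-en-1-yl]oxy}-2H-chromen-2-one | O=c1ccc2ccc(OC/C=C(C[Si](C)(C)C)/C[C@H]3O[C@H]3[C@]3(C)CC[C@H](O[Si](C)(C)C(C)(C)C)C3(C)C)cc2o1 | intermediate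
18 | 7-{[(3S,5S,6R,9R,10S)-3-[(tert-butyldimethylsilyl)oxy]-6-hydroxydrim-8(12)-en-11-yl]oxy}-2H-chromen-2-one | C=C1C[C@@H](O)[C@@H]2C(C)(C)[C@@H](O[Si](C)(C)C(C)(C)C)CC[C@@]2(C)[C@@H]1COc1ccc2ccc(=O)oc2c1 | intermediate
19 | 7-{[(3S,5S,6R,9R,10S)-6-acetoxy-3-[(tert-butyldimethylsilyl)oxy]drim-8(12)-en-11-yl]oxy}-2H-chromen-2-one | C=C1C[C@@H](OC(C)=O)[C@@H]2C(C)(C)[C@@H](O[Si](C)(C)C(C)(C)C)CC[C@@]2(C)[C@@H]1COc1ccc2ccc(=O)oc2c1 | intermediate
20 | Isofeterin, 7-{[(3S,5S,6R,9R,10S)-6-acetoxy-3-hydroxydrim-8(12)-en-11-yl]oxy}-2H-chromen-2-one | C=C1C[C@@H](OC(C)=O)[C@@H]2C(C)(C)[C@@H](O)CC[C@@]2(C)[C@@H]1COc1ccc2ccc(=O)oc2c1 | target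

**Step count and risks**
Total step count: 15. Longest linear sequence: 15 steps (from 1).

Steps most likely to fail:

1. Step 13 (proposed new method). The oxirane may open with hydride shift, or with migration of C1 or the methyl group instead of C4. The silyl ether oxygen, which sits cis to the oxiranyl arm, may intercept C5. The allylsilane or the coumarin may interfere before the shift, or the C10 cation may lose a proton before ring B closes. The fallback separates the two events and runs each as a reaction of established type; it sets out from 14 and comes back at 18. The ring enlargement is carried out alone on 14, whose allylsilane is deactivated by the ester: Sc(OTf)3 (cat.) in wet hexafluoroisopropanol at 0 °C opens the oxirane with the 1,2-shift of C4 (solvolytic Wagner–Meerwein enlargement of a cyclopentylcarbinyl cation), and water captures the tertiary cation to give the ring-enlarged diol ester F1 (C10 carbinol, either epimer). DIBAL-H (CH2Cl2, −78 °C) reduces the ester to the triol F2, and a Mitsunobu reaction with 16 at the primary allylic hydroxyl gives the aryl ether F3. SnCl4 (CH2Cl2, −78 °C) then ionizes the tertiary alcohol and the allylsilane closes ring B (tertiary-cation/allylsilane cyclization) to 18.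

2. Step 10. Facial selectivity may be poor, or oxygen transfer sluggish, on a non-conjugated cis olefin that carries a neopentyl-type substituent. The fallback gives up reagent control; it sets out from 13 and comes back at 14. Dimethyldioxirane (acetone, −20 °C) epoxidizes only the isolated Z olefin and gives 14 together with its oxirane-face diastereomer F4. Because C3 and the ring carbon are already fixed, the two are diastereomers and are separated by chromatography (preparative HPLC if needed); 14 goes on to step 11.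

3. Step 6. The carboxylate ylide may fragment by β-elimination before it adds to the hindered neopentyl aldehyde, and Z selectivity may erode. The fallback builds the Z olefin from an alkyne; it sets out from 7 and comes back at 9. Ohira–Bestmann homologation (dimethyl (1-diazo-2-oxopropyl)phosphonate, K2CO3, MeOH) gives the terminal alkyne F5. Its lithium acetylide (n-BuLi, THF, −78 °C) opens ethylene oxide in the presence of BF3·OEt2 to give the homopropargylic alcohol F6. Semihydrogenation (H2, Pd/CaCO3 poisoned with Pb(OAc)2, quinoline) gives the Z-homoallylic alcohol F7, and oxidation with TEMPO/PhI(OAc)2 in aqueous MeCN gives acid 9.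

**Further compounds**
F1 | step 13 | methyl (Z)-5-hydroxy-5-[ring-A cyclohexyl]-3-[(trimethylsilyl)methyl]pent-2-enoate: ring A complete with C3 silyl ether, C5 and C6 as in 18, C10 tertiary carbinol (either epimer), ring B open | COC(=O)/C=C(C[Si](C)(C)C)/C[C@@H](O)[C@@H]1C(C)(C)[C@@H](O[Si](C)(C)C(C)(C)C)CCC1(C)O
F2 | step 13 | allylic alcohol from F1 (triol: primary allylic, secondary C6 and tertiary C10 hydroxyls) | OC/C=C(C[Si](C)(C)C)/C[C@@H](O)[C@@H]1C(C)(C)[C@@H](O[Si](C)(C)C(C)(C)C)CCC1(C)O
F3 | step 13 | 7-coumarinyl ether of F2 at the primary allylic oxygen | O=c1ccc2ccc(OC/C=C(C[Si](C)(C)C)/C[C@@H](O)[C@@H]3C(C)(C)[C@@H](O[Si](C)(C)C(C)(C)C)CCC3(C)O)cc2o1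
F4 | step 10 | methyl (Z)-4-[(2S,3R)-3-{(1R,3S)-3-[(tert-butyldimethylsilyl)oxy]-1,2,2-trimethylcyclopentyl}oxiran-2-yl]-3-[(trimethylsilyl)methyl]but-2-enoate | COC(=O)/C=C(C[Si](C)(C)C)/C[C@@H]1O[C@@H]1[C@]1(C)CC[C@H](O[Si](C)(C)C(C)(C)C)C1(C)C
F5 | step 6 | tert-butyl{[(1S,3S)-3-ethynyl-2,2,3-trimethylcyclopentyl]oxy}dimethylsilane | C#C[C@]1(C)CC[C@H](O[Si](C)(C)C(C)(C)C)C1(C)C
F6 | step 6 | 4-{(1S,3S)-3-[(tert-butyldimethylsilyl)oxy]-1,2,2-trimethylcyclopentyl}but-3-yn-1-ol | OCCC#C[C@]1(C)CC[C@H](O[Si](C)(C)C(C)(C)C)C1(C)C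
F7 | step 6 | (Z)-4-{(1S,3S)-3-[(tert-butyldimethylsilyl)oxy]-1,2,2-trimethylcyclopentyl}but-3-en-1-ol | OCC/C=C\[C@]1(C)CC[C@H](O[Si](C)(C)C(C)(C)C)C1(C)C
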